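## The problem

Target 14, 3-(2,4-dihydroxyphenyl)-7-hydroxy-5-methoxy-8-(2-methylbut-3-en-2-yl)-2H-chromen-2-one, is a 3-arylcoumarin in which benzo ring A (C4a–C8a) is fused to pyranone ring B (O1, C2, C3, C4) and C3 carries resorcinol ring C through the C3–C1' bond. Ring A keeps a single hydrogen (C6–H) and bears OMe at C5, OH at C7 and, at C8, a quaternary benzylic carbon wedged between O7 and the ring oxygen O1, the most crowded bond of the molecule. There is no stereocentre, so no centre controls another; the only stereochemical element on the way is the geometry of the alkene that becomes C3=C4. Four oxygens have to be told apart: O5 is methylated, O7 must be addressed alone on the way to the C8 side chain, and O2' and O4' stay masked until the last step. The terminal vinyl group next to the C7 phenol does not tolerate strong acid (ring closure to a dihydrofuran), hydrogenation or palladium chemistry, the lactone opens in strong aqueous base, and the electron-rich rings are sensitive to oxidants. C2 is a carbonyl carbon with only two neighbours, O1 and C3; taking it out as carbon monoxide leaves a 2-hydroxystilbene of E geometry, in which the C3–H bond and the C8a hydroxyl sit on the same side of the double bond, the arrangement that a phenol-directed alkenyl C–H carbonylation needs. A 1,1-dimethylallyl group ortho to a phenol is in turn the imprint of a [3,3] shift of an O7 prenyl ether.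

## Retrosynthesis

Coumarin numbering is used for all intermediates.

**14 from 12.** No skeletal bond is cut. The last operation strips the two MOM ethers of ring C (giving diol butanoate 13) and then the O7 butanoate. MOM is chosen for ring C because dilute methanolic acid removes it; benzyl ethers there would need hydrogenolysis, which would saturate the vinyl group. The order matters: the acid is applied while O7 is still acylated, so that no free hydroxyl flanks the 1,1-dimethylallyl group in acid and the side chain cannot close onto O7. The ester is then taken off with mild base.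

**12 from 10.** The C8–C(quaternary) bond is cut and the other allyl terminus is reconnected to O7, giving prenyl ether 10 (aromatic Claisen rearrangement via phenol 11, trapped as ester 12). The neighbouring cuts are worse. Friedel–Crafts alkylation with a tertiary allyl cation delivers the linear prenyl group or a chroman. Cutting the methyl and vinyl bonds of the quaternary carbon forces the side chain into the synthesis before ring B exists. The precursor loses the only quaternary carbon. The forward reaction must choose C8 over C6 and must stop at the ortho stage.

**10 from 9 from 8.** The O7–C bond of the prenyl ether is cut to give phenol 9, which comes from benzyl ether 8. A benzyl ether on O7 is orthogonal to the MOM ethers of ring C, so O7 alone is freed and the prenylation does not depend on acidity differences between three phenols. The prenyl ether itself cannot be carried through the palladium steps because zerovalent palladium would ionise it. The hydrogenolysis must spare C3=C4.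

**8 from 6 and 7.** C2–C3 and C2–O1 are cut, ring B disappears, and the precursors are stilbene phenol 6 and carbon monoxide 7. Cutting only the lactone C–O bond would require a trisubstituted Z-configured α-arylcinnamate. Cutting C3–C1' would require the coumarin to exist first. Precursor 6 has no heterocycle and no carbonyl group. The forward step demands one free phenol, the E alkene, and carbonylation in preference to closure to a benzofuran.

**6 from 3 and 5.** The aryl–vinyl bond on the ring C side (the future C3–C1' bond) is cut, which is a Mizoroki–Heck arylation of vinylphenol 3 by bromide 5. The alternative cut through the central double bond (phosphonate olefination) needs the phenol masked, because its phenoxide deactivates the aldehyde. It also needs a labile 2,4-dialkoxybenzyl halide and four more steps. The Heck reaction gives the E alkene with the phenol free. It must arylate the terminal carbon and tolerate the phenol.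

**3 from 2 from 1; 5 from 4.** Vinylphenol 3 comes from salicylaldehyde 2 by methylenation, and 2 from aldehyde 1 by benzylation of the non-chelated 4-hydroxyl. Aldehyde 1 already carries the O5 methyl ether, so O5 and O7 never need to be told apart later. Bromide 5 is the bis-MOM ether of 4-bromoresorcinol 4.

## Roads not taken

**Alternative 1:** The cut is made at the quaternary carbon itself. Its methyl and vinyl bonds are formed on a symmetric ring A ketone, 1-[2,6-bis(tert-butoxycarbonyloxy)-4-methoxyphenyl]ethan-1-one A1, long before ring B exists. In the forward key step MeMgBr attacks the ketone of A1 and the resulting tertiary alkoxide picks up the neighbouring Boc group. Expulsion of tert-butyl carbonate generates an ortho-quinone methide, and CH2=CHMgBr then attacks its exocyclic carbon to give tert-butyl 3-hydroxy-5-methoxy-2-(2-methylbut-3-en-2-yl)phenyl carbonate A2.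
- Merits: the 1,1-dimethylallyl group is placed between the two ring A oxygens with no C6/C8 question, and the two oxygens emerge differentiated. In positional certainty this road is better than the Claisen step of the chosen plan.
- Weak points: formylation at a hindered carbon, ring B and the C3–aryl bond must all be built on a ring that already carries the terminal alkene beside a phenol. Acidic formylation invites closure to a dihydrobenzofuran, and any palladium-based ring construction meets a monosubstituted alkene. The key step solves the side chain only, so the route is longer.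
- Comparison: the chosen plan gives up the positional certainty of A2. In return it introduces the sensitive alkene in the penultimate step, after every metal-, hydrogen- and oxidant-based step, and it relies on the established bond fixation of 7-oxygenated coumarins to guide the shift to C8.

**Alternative 2:** The cut is at C4–C4a and O1–C2 (Pechmann closure). Benzene-1,3,5-triol A3 and ethyl 2-(2,4-diisopropoxyphenyl)-3-oxopropanoate A4 would be combined in protic acid, the formyl carbon substituting the arene and the ester lactonising, to give 3-(2,4-diisopropoxyphenyl)-5,7-dihydroxy-2H-chromen-2-one A5.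
- Merits: the arylcoumarin core arises in one metal-free step from a symmetric phenol, with no regiochemical issue and no CO. In step count to the core and in documented reliability this road is better than the chosen plan.
- Weak points: A5 has O5 and O7 both free, so prenylation of O7 and methylation of O5 must be sequenced afterwards. The α-formyl ester A4 is prone to deformylation in strong acid. The isopropyl ethers need BCl3 at the end, when the molecule contains the acid-sensitive ortho-(1,1-dimethylallyl)phenol and a methyl ether.
- Comparison: the chosen plan is longer to the core. It sets against this an O5 methyl ether that comes with 1, an O7 singled out by an orthogonal benzyl ether, and a final deprotection in dilute acid that is run while O7 is still acylated.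

**Alternative 3:** The C3–C1' bond is made by a biomimetic 1,2-aryl shift. The chalcone (E)-1-[4-(benzyloxy)-2-hydroxy-6-methoxyphenyl]-3-[2,4-bis(benzyloxy)phenyl]prop-2-en-1-one A6 would be oxidised by Tl(NO3)3 in methanol. The aryl group of ring C shifts from the β-carbon to the α-carbon of the enone, which creates the C3–C1' bond, and the rearranged acetal is cyclised with acid through O1–C2 to the isoflavone 7-(benzyloxy)-3-[2,4-bis(benzyloxy)phenyl]-5-methoxy-4H-chromen-4-one A7.
- Merits: A6 comes from a single aldol condensation, and the oxidative aryl shift is better documented than the carbonylation of a β-aryl vinylphenol. On reliability of the key step this road is ahead.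
- Weak points: A7 has its carbonyl at C4 and a CH at C2, so the oxidation pattern must be transposed over several redox steps. The oxidant is stoichiometric, toxic trivalent thallium. The three benzyl ethers must be hydrogenolysed before the alkene arrives, which leaves three free phenols to prenylate selectively.
- Comparison: the chosen plan inserts C2 at the correct oxidation level with catalytic palladium and needs no redox correction. Its price is a less proven key step, covered by a fallback below.

Key step: step 5

Remark: carbon monoxide is counted as building block 7 because its carbon becomes C2. The target has no stereocentre, so the only stereochemical element set in the route is the E double bond of 6.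

## Route

Step 1
Reactants: 1 2,4-dihydroxy-6-methoxybenzaldehyde
Product: 2 4-(benzyloxy)-2-hydroxy-6-methoxybenzaldehyde
Conditions: BnBr (1.05 equiv), K2CO3 (1.1 equiv), acetone, 50 °C
Reagents that add atoms: benzyl bromide, BrCc1ccccc1
Why: Williamson etherification; the 2-hydroxyl is hydrogen-bonded to the aldehyde and hindered by it, so the more acidic, free 4-hydroxyl should be alkylated selectively with one equivalent of bromide and a mild base.

Step 2
Reactants: 2 4-(benzyloxy)-2-hydroxy-6-methoxybenzaldehyde
Product: 3 5-(benzyloxy)-2-ethenyl-3-methoxyphenol
Conditions: Ph3PCH3Br (2.5 equiv), KOtBu (2.4 equiv), THF, 0 °C to rt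
Reagents that add atoms: methyltriphenylphosphonium bromide, C[P+](c1ccccc1)(c1ccccc1)c1ccccc1.[Br-]
Why: Wittig methylenation with excess unstabilised ylide (one equivalent is spent on the phenol), the usual entry to 2-vinylphenols from salicylaldehydes; Ph3P=CH2 is reactive enough for the phenoxide-deactivated aldehyde. Phenol 3 is acid-sensitive and should be purified on base-washed silica and used promptly.

Step 3
Reactants: 4 4-bromobenzene-1,3-diol
Product: 5 1-bromo-2,4-bis(methoxymethoxy)benzene
Conditions: MOMCl, i-Pr2NEt, CH2Cl2, 0 °C to rt
Reagents that add atoms: chloromethyl methyl ether, COCCl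
Why: Standard acetal protection of both phenols; MOM ethers should survive the basic palladium steps and the thermal rearrangement and leave under dilute acid at the end.

Step 4
Reactants: 3 5-(benzyloxy)-2-ethenyl-3-methoxyphenol; 5 1-bromo-2,4-bis(methoxymethoxy)benzene
Product: 6 5-(benzyloxy)-2-[(E)-2-[2,4-bis(methoxymethoxy)phenyl]ethenyl]-3-methoxyphenol
Conditions: Pd2(dba)3 (2.5 mol %), P(t-Bu)3·HBF4 (10 mol %), Cy2NMe, 1,4-dioxane, 90 °C, argon
Reagents that add atoms: none
Why: Mizoroki–Heck arylation: oxidative addition of 5 to zerovalent palladium, syn-carbopalladation with the aryl group going to the unhindered terminal carbon, and syn-β-hydride elimination should give the 1,2-disubstituted alkene with E geometry. The bulky electron-rich phosphine is chosen for the electron-rich, ortho-substituted bromide, and the amine base leaves the phenol free; air is excluded so that 6 does not cyclise oxidatively.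

Step 5
Reactants: 6 5-(benzyloxy)-2-[(E)-2-[2,4-bis(methoxymethoxy)phenyl]ethenyl]-3-methoxyphenol; 7 carbon monoxide
Product: 8 7-(benzyloxy)-3-[2,4-bis(methoxymethoxy)phenyl]-5-methoxy-2H-chromen-2-one
Conditions: Pd(OAc)2 (10 mol %), 1,4-benzoquinone (2 equiv), MeCN, 90 °C, under CO (5 atm)
Reagents that add atoms: none
Why: Pd(OAc)2 exchanges an acetate for the phenoxide of 6, and acetate-assisted cleavage of the vinylic C3–H, which in the E alkene lies cis to ring A, gives the six-membered oxapalladacycle (Pd, O1, C8a, C4a, C4, C3). CO inserts into the Pd–C3 bond and C–O reductive elimination from the acyl palladium phenoxide forms O1–C2, releasing 8 and zerovalent palladium, which benzoquinone reoxidises to divalent palladium. The closest known reaction type is the palladium-catalysed oxidative cyclocarbonylation of 2-vinylphenols to coumarins, of which β-aryl members such as 6 are a sparsely documented subset. Ring B closes as a six-membered lactone in a [5+1] sense, CO supplying C2, and the closing event is the acyl–oxygen reductive elimination; a path through an aryloxycarbonyl palladium species that inserts the alkene would converge on the same product. No stereocentre is formed. The step needs site selectivity, secured by the single free phenol (O7 is a benzyl ether, O2' and O4' are MOM ethers), geometric selectivity, secured by the E alkene from step 4 (C3–H and not ring C faces the phenol), and chemoselectivity against 5-endo oxypalladation to a 2-arylbenzofuran, for which a CO-saturated, less electrophilic palladium centre and the acetate base should favour the carbonylative path.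

Step 6
Reactants: 8 7-(benzyloxy)-3-[2,4-bis(methoxymethoxy)phenyl]-5-methoxy-2H-chromen-2-one
Product: 9 3-[2,4-bis(methoxymethoxy)phenyl]-7-hydroxy-5-methoxy-2H-chromen-2-one
Conditions: H2 (1 atm), 10% Pd/C, EtOAc–THF, rt
Reagents that add atoms: none
Why: Hydrogenolysis of the benzyl aryl ether; MOM ethers and the lactone are inert, and the trisubstituted, doubly aryl-conjugated C3–C4 double bond should reduce much more slowly, so the reaction is stopped after one equivalent of hydrogen.

Step 7
Reactants: 9 3-[2,4-bis(methoxymethoxy)phenyl]-7-hydroxy-5-methoxy-2H-chromen-2-one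
Product: 10 3-[2,4-bis(methoxymethoxy)phenyl]-5-methoxy-7-[(3-methylbut-2-en-1-yl)oxy]-2H-chromen-2-one
Conditions: prenyl bromide, K2CO3, acetone, 50 °C
Reagents that add atoms: 1-bromo-3-methylbut-2-ene, CC(C)=CCBr
Why: Williamson etherification of the only free hydroxyl; the 7-hydroxyl of a coumarin is a vinylogous carboxylic acid and should be alkylated cleanly by an allylic bromide and carbonate base.

Step 8
Reactants: 10 3-[2,4-bis(methoxymethoxy)phenyl]-5-methoxy-7-[(3-methylbut-2-en-1-yl)oxy]-2H-chromen-2-one
Product: 12 3-[2,4-bis(methoxymethoxy)phenyl]-5-methoxy-8-(2-methylbut-3-en-2-yl)-2-oxo-2H-chromen-7-yl butanoate, via the free C7 phenol 11 (not isolated)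
Conditions: (n-PrCO)2O, PhNEt2, 185 °C, argon
Reagents that add atoms: butanoic anhydride, CCCC(=O)OC(=O)CCC
Why: Aromatic Claisen rearrangement: the [3,3] shift delivers the tertiary allyl terminus to an ortho carbon, and bond fixation in coumarins (higher C7–C8 than C6–C7 bond order) together with the 5-methoxy group beside C6 should direct it to C8. Acylation of phenol 11 in the flask removes the hydroxyl proton that the abnormal Claisen pathway and dihydrofuran closure need, and the amine solvent buffers the butanoic acid so that the MOM ethers persist.

Step 9
Reactants: 12 3-[2,4-bis(methoxymethoxy)phenyl]-5-methoxy-8-(2-methylbut-3-en-2-yl)-2-oxo-2H-chromen-7-yl butanoate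
Product: 14 3-(2,4-dihydroxyphenyl)-7-hydroxy-5-methoxy-8-(2-methylbut-3-en-2-yl)-2H-chromen-2-one, via the ring C diol butanoate 13 (not isolated)
Conditions: HCl (1 M in MeOH), 45 °C; then K2CO3 (excess), MeOH, rt, argon; acidify on work-up
Reagents that add atoms: none
Why: Acid-catalysed acetal exchange of the two MOM ethers with methanol is run first, while O7 is still acylated, so that no free hydroxyl sits beside the 1,1-dimethylallyl group in acid and closure to a dihydrofuran is excluded. Carbonate-mediated methanolysis (transesterification) of the aryl butanoate 13 then frees O7 under conditions that leave the alkene untouched, and any lactone opened by methoxide recloses on acidification.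

## Compound list

1 | 2,4-dihydroxy-6-methoxybenzaldehyde | COc1cc(O)cc(O)c1C=O | starting material
2 | 4-(benzyloxy)-2-hydroxy-6-methoxybenzaldehyde | COc1cc(OCc2ccccc2)cc(O)c1C=O | intermediate
3 | 5-(benzyloxy)-2-ethenyl-3-methoxyphenol | C=Cc1c(O)cc(OCc2ccccc2)cc1OC | intermediate
4 | 4-bromobenzene-1,3-diol | Oc1ccc(Br)c(O)c1 | starting material
5 | 1-bromo-2,4-bis(methoxymethoxy)benzene | COCOc1ccc(Br)c(OCOC)c1 | intermediate
6 | 5-(benzyloxy)-2-[(E)-2-[2,4-bis(methoxymethoxy)phenyl]ethenyl]-3-methoxyphenol | COCOc1ccc(/C=C/c2c(O)cc(OCc3ccccc3)cc2OC)c(OCOC)c1 | intermediate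
7 | carbon monoxide | [C-]#[O+] | starting material
8 | 7-(benzyloxy)-3-[2,4-bis(methoxymethoxy)phenyl]-5-methoxy-2H-chromen-2-one | COCOc1ccc(-c2cc3c(OC)cc(OCc4ccccc4)cc3oc2=O)c(OCOC)c1 | intermediate
9 | 3-[2,4-bis(methoxymethoxy)phenyl]-7-hydroxy-5-methoxy-2H-chromen-2-one | COCOc1ccc(-c2cc3c(OC)cc(O)cc3oc2=O)c(OCOC)c1 | intermediate
10 | 3-[2,4-bis(methoxymethoxy)phenyl]-5-methoxy-7-[(3-methylbut-2-en-1-yl)oxy]-2H-chromen-2-one | COCOc1ccc(-c2cc3c(OC)cc(OCC=C(C)C)cc3oc2=O)c(OCOC)c1 | intermediate
11 | 3-[2,4-bis(methoxymethoxy)phenyl]-7-hydroxy-5-methoxy-8-(2-methylbut-3-en-2-yl)-2H-chromen-2-one | C=CC(C)(C)c1c(O)cc(OC)c2cc(-c3ccc(OCOC)cc3OCOC)c(=O)oc12 | intermediate (not isolated)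
12 | 3-[2,4-bis(methoxymethoxy)phenyl]-5-methoxy-8-(2-methylbut-3-en-2-yl)-2-oxo-2H-chromen-7-yl butanoate | C=CC(C)(C)c1c(OC(=O)CCC)cc(OC)c2cc(-c3ccc(OCOC)cc3OCOC)c(=O)oc12 | intermediate
13 | 3-(2,4-dihydroxyphenyl)-5-methoxy-8-(2-methylbut-3-en-2-yl)-2-oxo-2H-chromen-7-yl butanoate | C=CC(C)(C)c1c(OC(=O)CCC)cc(OC)c2cc(-c3ccc(O)cc3O)c(=O)oc12 | intermediate (not isolated)
14 | 3-(2,4-dihydroxyphenyl)-7-hydroxy-5-methoxy-8-(2-methylbut-3-en-2-yl)-2H-chromen-2-one | C=CC(C)(C)c1c(O)cc(OC)c2cc(-c3ccc(O)cc3O)c(=O)oc12 | target

## Step count and risks

Total: 9 steps. Longest linear sequence: 8 steps (1 → 2 → 3 → 6 → 8 → 9 → 10 → 12 → 14; bromide 5 joins at step 4).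

**Step 5 (key step).** The most likely failure is oxidative cyclisation: the phenoxide attacks the palladium-bound alkene and β-hydride elimination follows, giving a benzofuran. 2-Hydroxystilbenes are predisposed to this, and C3–H palladation is slowed by the twist that the two ortho substituents of ring A impose on the alkene. Conjugate addition of the electron-rich phenol to benzoquinone is a second drain; O2 with Cu(OAc)2 as terminal oxidant would be tried first. The fallback sets out from aldehyde 2 and returns at coumarin 8. Commercial (2,4-dihydroxyphenyl)acetic acid would be exhaustively alkylated with MOMCl and i-Pr2NEt to methoxymethyl 2-[2,4-bis(methoxymethoxy)phenyl]acetate F1. LiOH hydrolysis would give 2-[2,4-bis(methoxymethoxy)phenyl]acetic acid F2. Perkin–Oglialoro condensation of F2 with 2 (Ac2O, Et3N, 110 °C) would close ring B by aldol condensation and lactonisation to give 8.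

**Step 4.** Oxidative addition of the electron-rich, ortho-substituted bromide may be slow, and the electron-rich vinylphenol 3 may oligomerise at 90 °C before it couples; some arylation at the internal carbon is also possible. The fallback sets out from 2 and returns at 6 by a phosphonate olefination with the phenol masked. Aldehyde 2 would be allylated (allyl bromide, K2CO3, DMF) to 4-(benzyloxy)-2-methoxy-6-(prop-2-en-1-yloxy)benzaldehyde F3. Bromide 5 would be converted by bromine–lithium exchange (n-BuLi, THF, −78 °C) and DMF into 2,4-bis(methoxymethoxy)benzaldehyde F4, and this would be reduced with NaBH4 to [2,4-bis(methoxymethoxy)phenyl]methanol F5. Appel-type chlorination (PPh3, N-chlorosuccinimide) would give 1-(chloromethyl)-2,4-bis(methoxymethoxy)benzene F6, and Michaelis–Arbuzov reaction with P(OEt)3 would give diethyl {[2,4-bis(methoxymethoxy)phenyl]methyl}phosphonate F7. Horner–Wadsworth–Emmons reaction of F7 (NaH, THF) with F3 should give the E alkene 5-(benzyloxy)-1-methoxy-3-(prop-2-en-1-yloxy)-2-[(E)-2-[2,4-bis(methoxymethoxy)phenyl]ethenyl]benzene F8. Pd(PPh3)4 with morpholine would then remove the allyl group to give 6.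

**Step 8.** The shift may go to C6 instead of C8. If acylation lags, the allyl group may migrate onward by Cope shifts or the abnormal Claisen pathway, and the MOM ethers may be lost at 185 °C. The fallback sets out from phenol 9 and returns at target 14 without a thermal step. Electrophilic iodination (N-iodosuccinimide, MeCN), which in 7-hydroxycoumarins goes to C8, would give 3-[2,4-bis(methoxymethoxy)phenyl]-7-hydroxy-8-iodo-5-methoxy-2H-chromen-2-one F9. MOMCl and i-Pr2NEt would give 3-[2,4-bis(methoxymethoxy)phenyl]-8-iodo-5-methoxy-7-(methoxymethoxy)-2H-chromen-2-one F10. A branch-selective palladium-catalysed Suzuki–Miyaura coupling with 3-methylbut-2-enylboronic acid pinacol ester (bulky biarylphosphine ligand, K3PO4) would give 3-[2,4-bis(methoxymethoxy)phenyl]-5-methoxy-7-(methoxymethoxy)-8-(2-methylbut-3-en-2-yl)-2H-chromen-2-one F11. Brief treatment with dilute HCl in methanol at room temperature would release 14.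

**Step 6.** Hydrogen may also add to the C3–C4 double bond, because the same catalyst that cleaves the benzyl ether can reduce a coumarin. The fallback sets out from 8 and returns at 9. Hydrogenation is run to completion to give racemic 3-[2,4-bis(methoxymethoxy)phenyl]-7-hydroxy-5-methoxy-3,4-dihydro-2H-chromen-2-one F12. Dehydrogenation with DDQ in 1,4-dioxane, which starts by hydride abstraction at the C4 position para to the C7 hydroxyl, would then restore the double bond and give 9.

## Further compounds

F1 | step 5 | methoxymethyl 2-[2,4-bis(methoxymethoxy)phenyl]acetate | COCOC(=O)Cc1ccc(OCOC)cc1OCOC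
F2 | step 5 | 2-[2,4-bis(methoxymethoxy)phenyl]acetic acid | OC(=O)Cc1ccc(OCOC)cc1OCOC
F3 | step 4 | 4-(benzyloxy)-2-methoxy-6-(prop-2-en-1-yloxy)benzaldehyde | C=CCOc1cc(OCc2ccccc2)cc(OC)c1C=O
F4 | step 4 | 2,4-bis(methoxymethoxy)benzaldehyde | COCOc1ccc(C=O)c(OCOC)c1
F5 | step 4 | [2,4-bis(methoxymethoxy)phenyl]methanol | COCOc1ccc(CO)c(OCOC)c1
F6 | step 4 | 1-(chloromethyl)-2,4-bis(methoxymethoxy)benzene | COCOc1ccc(CCl)c(OCOC)c1
F7 | step 4 | diethyl {[2,4-bis(methoxymethoxy)phenyl]methyl}phosphonate | CCOP(=O)(OCC)Cc1ccc(OCOC)cc1OCOC
F8 | step 4 | 5-(benzyloxy)-1-methoxy-3-(prop-2-en-1-yloxy)-2-[(E)-2-[2,4-bis(methoxymethoxy)phenyl]ethenyl]benzene | C=CCOc1cc(OCc2ccccc2)cc(OC)c1/C=C/c1ccc(OCOC)cc1OCOC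
F9 | step 8 | 3-[2,4-bis(methoxymethoxy)phenyl]-7-hydroxy-8-iodo-5-methoxy-2H-chromen-2-one | COCOc1ccc(-c2cc3c(OC)cc(O)c(I)c3oc2=O)c(OCOC)c1
F10 | step 8 | 3-[2,4-bis(methoxymethoxy)phenyl]-8-iodo-5-methoxy-7-(methoxymethoxy)-2H-chromen-2-one | COCOc1ccc(-c2cc3c(OC)cc(OCOC)c(I)c3oc2=O)c(OCOC)c1
F11 | step 8 | 3-[2,4-bis(methoxymethoxy)phenyl]-5-methoxy-7-(methoxymethoxy)-8-(2-methylbut-3-en-2-yl)-2H-chromen-2-one | C=CC(C)(C)c1c(OCOC)cc(OC)c2cc(-c3ccc(OCOC)cc3OCOC)c(=O)oc12
F12 | step 6 | 3-[2,4-bis(methoxymethoxy)phenyl]-7-hydroxy-5-methoxy-3,4-dihydro-2H-chromen-2-one (racemic) | COCOc1ccc(C2Cc3c(OC)cc(O)cc3OC2=O)c(OCOC)c1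
A1 | alternative 1 | 1-[2,6-bis(tert-butoxycarbonyloxy)-4-methoxyphenyl]ethan-1-one | CC(=O)c1c(OC(=O)OC(C)(C)C)cc(OC)cc1OC(=O)OC(C)(C)C
A2 | alternative 1 | tert-butyl 3-hydroxy-5-methoxy-2-(2-methylbut-3-en-2-yl)phenyl carbonate | C=CC(C)(C)c1c(O)cc(OC)cc1OC(=O)OC(C)(C)C
A3 | alternative 2 | benzene-1,3,5-triol | Oc1cc(O)cc(O)c1
A4 | alternative 2 | ethyl 2-(2,4-diisopropoxyphenyl)-3-oxopropanoate | CCOC(=O)C(C=O)c1ccc(OC(C)C)cc1OC(C)C
A5 | alternative 2 | 3-(2,4-diisopropoxyphenyl)-5,7-dihydroxy-2H-chromen-2-one | CC(C)Oc1ccc(-c2cc3c(O)cc(O)cc3oc2=O)c(OC(C)C)c1
A6 | alternative 3 | (E)-1-[4-(benzyloxy)-2-hydroxy-6-methoxyphenyl]-3-[2,4-bis(benzyloxy)phenyl]prop-2-en-1-one | COc1cc(OCc2ccccc2)cc(O)c1C(=O)/C=C/c1ccc(OCc2ccccc2)cc1OCc1ccccc1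
A7 | alternative 3 | 7-(benzyloxy)-3-[2,4-bis(benzyloxy)phenyl]-5-methoxy-4H-chromen-4-one | COc1cc(OCc2ccccc2)cc2occ(-c3ccc(OCc4ccccc4)cc3OCc3ccccc3)c(=O)c12
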